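## Retrosynthetic overview

- The chromene C3=C4 bond of ring B's dimethylpyran is unveiled last, by dehydrogenating the corresponding 2,2-dimethylchroman isoflavone, so that no second alkene is present when the carbene is used.
- The strategy rests on the pyran-4-one ring C, O1–C2H=C3(aryl)–C4(=O)–C4a–C8a. It is read as a 3-oxybenzofuran (O1–C2H=C3(O)–C3a–C7a) with one extra carbon, the aryl-bearing C3, inserted between furan C2 and C3.
- Disconnecting chromone bonds C2–C3 and C3–C4 gives 3-(tert-butyldimethylsilyloxy)-6-methoxybenzofuran and an aryl(chloro)carbene released from a 3-aryl-3-chlorodiazirine.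
- The diazirine comes from the amidine, the nitrile and 5-methoxy-2,2-dimethylchroman-6-carbaldehyde, itself made by prenal annulation of 2,4-dihydroxybenzaldehyde, hydrogenation and O-methylation.
- Ring order: ring A is bought with the benzofuranone; the dimethylpyran ring is built in step 1, the diazirine in step 6, ring C by one-carbon enlargement of the furan in step 8, and the chromene unsaturation in step 9.

Key step: step 8

Remark on the chemistry: the target has no stereocentre. The chlorocyclopropane formed in the key step is expected as a racemate and as a mixture of epimers at the chlorine-bearing carbon; all three of its stereocentres are lost in the same flask, so its SMILES carries no descriptors.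

## Route

Step 1
Reactants: 1 2,4-dihydroxybenzaldehyde; 2 3-methylbut-2-enal
Product: 4 5-hydroxy-2,2-dimethyl-2H-chromene-6-carbaldehyde, via quinone methide dienone 3 (not isolated)
Conditions: pyridine, 140 °C, sealed tube
Reagents that add atoms: none
Why: Condensation of the enal at C3 of the resorcinol unit (the carbon between the two hydroxyls), dehydration to dienone 3 and oxa-6π electrocyclisation through the unchelated 4-oxygen is the established chromenylation of 2,4-dihydroxyaryl carbonyl compounds; the 2-hydroxyl stays hydrogen bonded to the formyl group, so the angular 5-hydroxy-6-formyl chromene should result.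

Step 2
Reactants: 4 5-hydroxy-2,2-dimethyl-2H-chromene-6-carbaldehyde
Product: 5 5-hydroxy-2,2-dimethylchroman-6-carbaldehyde
Conditions: H2 (1 atm), Pd/C (10% Pd on carbon), EtOAc, rt, stopped after one equivalent of H2
Reagents that add atoms: none
Why: Heterogeneous catalytic hydrogenation should saturate the cis-disubstituted styrenic C3=C4 bond much faster than it reduces the chelated aryl aldehyde.

Step 3
Reactants: 5 5-hydroxy-2,2-dimethylchroman-6-carbaldehyde
Product: 6 5-methoxy-2,2-dimethylchroman-6-carbaldehyde
Conditions: MeI, K2CO3, DMF, 40 °C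
Reagents that add atoms: iodomethane, CI
Why: Williamson O-methylation of the only phenol; DMF and gentle warming overcome the hydrogen bond to the neighbouring formyl group.

Step 4
Reactants: 6 5-methoxy-2,2-dimethylchroman-6-carbaldehyde
Product: 8 5-methoxy-2,2-dimethylchroman-6-carbonitrile, via aldoxime 7 (not isolated)
Conditions: NH2OH·HCl, DMSO, 100 °C
Reagents that add atoms: hydroxylamine hydrochloride, NO.Cl
Why: One-pot oximation and thermal dehydration of the aldoxime in DMSO is a standard aldehyde-to-nitrile conversion, and the aryl ethers are inert to the HCl released.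

Step 5
Reactants: 8 5-methoxy-2,2-dimethylchroman-6-carbonitrile
Product: 10 5-methoxy-2,2-dimethylchroman-6-carboximidamide hydrochloride, via N-lithio-N,N'-bis(trimethylsilyl)amidine 9 (not isolated)
Conditions: LiN(SiMe3)2, THF, 0 °C to rt; then HCl, EtOH, 0 °C
Reagents that add atoms: lithium bis(trimethylsilyl)amide, [Li]N([Si](C)(C)C)[Si](C)(C)C; hydrogen chloride, Cl
Why: Addition of the silylamide to the nitrile followed by cleavage of the N–Si and N–Li bonds with ethanolic HCl is the usual entry to aryl amidinium chlorides for Graham oxidation, and a single ortho methoxy group is tolerated in the addition.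

Step 6
Reactants: 10 5-methoxy-2,2-dimethylchroman-6-carboximidamide hydrochloride
Product: 12 3-chloro-3-(5-methoxy-2,2-dimethylchroman-6-yl)-3H-diazirine, via N,N'-dichloroamidine 11 (not isolated)
Conditions: aq NaOCl, NaCl, DMSO/pentane, 0 °C; pentane layer washed, dried and kept cold in the dark, never concentrated to dryness
Reagents that add atoms: sodium hypochlorite, [Na+].[O-]Cl; sodium chloride, [Na+].[Cl-] (chloride pool that returns to carbon)
Why: Graham oxidation, in which N-chlorination to the N,N'-dichloroamidine, base-induced N–N ring closure and return of chloride at carbon give the 3-aryl-3-chlorodiazirine; it is extracted into cold pentane as it forms, so contact of the electron-rich ring with hypochlorite is short.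

Step 7
Reactants: 13 6-methoxybenzofuran-3(2H)-one
Product: 14 3-(tert-butyldimethylsilyloxy)-6-methoxybenzofuran
Conditions: TBSOTf, Et3N, CH2Cl2, 0 °C
Reagents that add atoms: tert-butyldimethylsilyl trifluoromethanesulfonate, CC(C)(C)[Si](C)(C)OS(=O)(=O)C(F)(F)F
Why: Soft enolisation by Et3N and O-silylation by the silyl triflate is a standard silyl enol ether formation, driven here by the gain of furan aromaticity.

Step 8
Reactants: 12 3-chloro-3-(5-methoxy-2,2-dimethylchroman-6-yl)-3H-diazirine; 14 3-(tert-butyldimethylsilyloxy)-6-methoxybenzofuran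
Product: 18 7-methoxy-3-(5-methoxy-2,2-dimethylchroman-6-yl)-4H-chromen-4-one, via arylchlorocarbene 15 (not isolated), via chlorocyclopropane 16 (not isolated), via 4-siloxybenzopyrylium chloride 17 (not isolated)
Conditions: 12 (2 equiv, cold pentane solution), Na2CO3, MeCN, 50 °C, dark; aq NaHCO3 work-up
Reagents that add atoms: none
Why: Proposed new method: warming 12 should extrude N2 to give the electrophilic singlet arylchlorocarbene 15, which should add [2+1] to the most electron-rich π bond present, the C2=C3 enol ether bond of 14 activated by both O1 and the siloxy group, to give chlorocyclopropane 16. Loss of chloride from 16 with disrotatory two-electron opening of the former furan C2–C3 bond (concerted for the endo-chloro epimer, through the aryl-stabilised cyclopropyl cation for the exo epimer) should give the aromatic 3-aryl-4-siloxybenzopyrylium chloride 17, and chloride should then take the silyl group from oxygen to leave the C4 carbonyl of 18. Ring C is thus formed by one-carbon enlargement of the furan ring, which creates chromone bonds C2–C3 and C3–C4, and not by a cyclising attack. The closest known reactions are the arylchlorodiazirine carbon insertions into indoles, pyrroles and indenes (Ciamician–Dennstedt type) and the dihalocarbene ring expansions of benzofurans and of cyclic silyl enol ethers to α-halo enones; an arylchlorocarbene has not been combined with a 3-siloxybenzofuran. No stereocentre remains in 18, because the three of 16 are all flattened on opening. The site selectivity needed (furan enol ether rather than the dialkoxy ring B or C–H bonds) rests on the siloxy donor, on ring B being carried as the chroman so that no other alkene is present, and on Na2CO3 keeping the acid-labile enol ether intact.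

Step 9
Reactants: 18 7-methoxy-3-(5-methoxy-2,2-dimethylchroman-6-yl)-4H-chromen-4-one
Product: 19 7-methoxy-3-(5-methoxy-2,2-dimethyl-2H-chromen-6-yl)-4H-chromen-4-one (target)
Conditions: DDQ, 1,4-dioxane, reflux
Reagents that add atoms: none
Why: DDQ should abstract hydride from benzylic C4 of the chroman (the cation is stabilised by the C8a ring oxygen and the C5 methoxy group, both ortho to C4a) and loss of a C3 proton gives the 2H-chromene; this is a standard dehydrogenation of 2,2-dimethylchromans, in which the quaternary C2 stops further oxidation and the chromone is inert.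

## Compound list

1 | 2,4-dihydroxybenzaldehyde | O=Cc1ccc(O)cc1O | starting material
2 | 3-methylbut-2-enal | CC(C)=CC=O | starting material
3 | 2-hydroxy-3-(3-methylbut-2-en-1-ylidene)-4-oxocyclohexa-1,5-diene-1-carbaldehyde (formed in the flask, not isolated) | O=CC1=C(O)C(=CC=C(C)C)C(=O)C=C1 | intermediate
4 | 5-hydroxy-2,2-dimethyl-2H-chromene-6-carbaldehyde | O=Cc1ccc2OC(C)(C)C=Cc2c1O | intermediate
5 | 5-hydroxy-2,2-dimethylchroman-6-carbaldehyde | O=Cc1ccc2OC(C)(C)CCc2c1O | intermediate
6 | 5-methoxy-2,2-dimethylchroman-6-carbaldehyde | COc1c(C=O)ccc2OC(C)(C)CCc12 | intermediate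
7 | (E)-5-methoxy-2,2-dimethylchroman-6-carbaldehyde oxime (formed in the flask, not isolated) | COc1c(/C=N/O)ccc2OC(C)(C)CCc12 | intermediate
8 | 5-methoxy-2,2-dimethylchroman-6-carbonitrile | COc1c(C#N)ccc2OC(C)(C)CCc12 | intermediate
9 | N-lithio-N,N'-bis(trimethylsilyl)-5-methoxy-2,2-dimethylchroman-6-carboximidamide (formed in the flask, not isolated) | COc1c(C(=N[Si](C)(C)C)N([Li])[Si](C)(C)C)ccc2OC(C)(C)CCc12 | intermediate
10 | 5-methoxy-2,2-dimethylchroman-6-carboximidamide hydrochloride | COc1c(C(=N)N)ccc2OC(C)(C)CCc12.Cl | intermediate
11 | N,N'-dichloro-5-methoxy-2,2-dimethylchroman-6-carboximidamide (formed in the flask, not isolated) | COc1c(C(=NCl)NCl)ccc2OC(C)(C)CCc12 | intermediate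
12 | 3-chloro-3-(5-methoxy-2,2-dimethylchroman-6-yl)-3H-diazirine | COc1c(C2(Cl)N=N2)ccc2OC(C)(C)CCc12 | intermediate
13 | 6-methoxybenzofuran-3(2H)-one | COc1ccc2C(=O)COc2c1 | starting material
14 | 3-(tert-butyldimethylsilyloxy)-6-methoxybenzofuran | COc1ccc2c(O[Si](C)(C)C(C)(C)C)coc2c1 | intermediate
15 | chloro(5-methoxy-2,2-dimethylchroman-6-yl)carbene (formed in the flask, not isolated) | COc1c([C]Cl)ccc2OC(C)(C)CCc12 | intermediate
16 | 6b-(tert-butyldimethylsilyloxy)-1-chloro-4-methoxy-1-(5-methoxy-2,2-dimethylchroman-6-yl)-1a,6b-dihydro-1H-cyclopropa[b]benzofuran, racemic, both epimers at the chlorine-bearing carbon (formed in the flask, not isolated) | COc1ccc2c(c1)OC1C(Cl)(c3ccc4OC(C)(C)CCc4c3OC)C21O[Si](C)(C)C(C)(C)C | intermediate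
17 | 4-(tert-butyldimethylsilyloxy)-7-methoxy-3-(5-methoxy-2,2-dimethylchroman-6-yl)chromenylium chloride (formed in the flask, not isolated) | COc1ccc2c(O[Si](C)(C)C(C)(C)C)c(-c3ccc4OC(C)(C)CCc4c3OC)c[o+]c2c1.[Cl-] | intermediate
18 | 7-methoxy-3-(5-methoxy-2,2-dimethylchroman-6-yl)-4H-chromen-4-one | COc1ccc2c(=O)c(-c3ccc4OC(C)(C)CCc4c3OC)coc2c1 | intermediate
19 | 7-methoxy-3-(5-methoxy-2,2-dimethyl-2H-chromen-6-yl)-4H-chromen-4-one | COc1ccc2c(=O)c(-c3ccc4c(c3OC)C=CC(C)(C)O4)coc2c1 | target

## Step count and risks

Total step count: 9. Longest linear sequence: 8 (steps 1 to 6, then 8 and 9); step 7 is the one-step side branch.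

Steps most likely to fail:

1. Step 8. The carbene may be consumed by dimerisation or by reaction with solvent and moisture faster than it cyclopropanates. The enol ether may also be desilylated before it is intercepted, or the carbene may attack the dialkoxy ring B. Fallback by known chemistry, setting out from aldehyde 6 and returning at 18: Claisen–Schmidt condensation of 6 with commercial 1-(2-hydroxy-4-methoxyphenyl)ethanone (KOH, EtOH, rt) should give the chalcone (E)-1-(2-hydroxy-4-methoxyphenyl)-3-(5-methoxy-2,2-dimethylchroman-6-yl)prop-2-en-1-one F1. Oxidative rearrangement with Tl(NO3)3·3H2O in MeOH/HC(OMe)3 should then move the electron-rich dialkoxyaryl group by a 1,2-shift and give the racemic acetal 1-(2-hydroxy-4-methoxyphenyl)-3,3-dimethoxy-2-(5-methoxy-2,2-dimethylchroman-6-yl)propan-1-one F2. HCl in MeOH at reflux should close the pyranone with loss of methanol to give 18, which goes on to step 9.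

2. Step 6. Hypochlorite may chlorinate the activated ring position C8 (ortho to the ring oxygen, para to the methoxy group), and the donor-substituted diazirine may ionise at its C–Cl bond and decompose before use. Fallback that no longer needs the diazirine, setting out from aldehyde 6 and returning at 18 by the deoxybenzoin route: van Leusen reductive cyanation (TosMIC, KOtBu, DME, −40 °C; then MeOH, reflux) should give 2-(5-methoxy-2,2-dimethylchroman-6-yl)acetonitrile F3. Hoesch acylation of resorcinol (ZnCl2, HCl gas, Et2O, 0 °C) should give the ketiminium salt 1-(2,4-dihydroxyphenyl)-2-(5-methoxy-2,2-dimethylchroman-6-yl)ethan-1-iminium chloride F4, hydrolysed in hot water to 1-(2,4-dihydroxyphenyl)-2-(5-methoxy-2,2-dimethylchroman-6-yl)ethanone F5. Formylative cyclisation (BF3·OEt2, DMF, MsCl, 70 °C) should give 7-hydroxy-3-(5-methoxy-2,2-dimethylchroman-6-yl)-4H-chromen-4-one F6, and MeI with K2CO3 in acetone should methylate the one phenol to give 18.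

3. Step 9. Hydride abstraction may be slow because the chromone substituent lowers the donor strength of ring B, or the quinone may oxidise further or add to the product. Fallback through radical substitution and elimination, setting out from 18 and returning at 19: benzylic bromination at C4 (NBS, AIBN, PhCF3, reflux) should give racemic 3-(4-bromo-5-methoxy-2,2-dimethylchroman-6-yl)-7-methoxy-4H-chromen-4-one F7. Dehydrobromination with DBU in toluene at 80 °C should then give 19.

Further compounds
F1 | step 8 | (E)-1-(2-hydroxy-4-methoxyphenyl)-3-(5-methoxy-2,2-dimethylchroman-6-yl)prop-2-en-1-one | COc1ccc(C(=O)/C=C/c2ccc3OC(C)(C)CCc3c2OC)c(O)c1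
F2 | step 8 | 1-(2-hydroxy-4-methoxyphenyl)-3,3-dimethoxy-2-(5-methoxy-2,2-dimethylchroman-6-yl)propan-1-one (racemic) | COc1ccc(C(=O)C(C(OC)OC)c2ccc3OC(C)(C)CCc3c2OC)c(O)c1
F3 | step 6 | 2-(5-methoxy-2,2-dimethylchroman-6-yl)acetonitrile | N#CCc1ccc2OC(C)(C)CCc2c1OC
F4 | step 6 | 1-(2,4-dihydroxyphenyl)-2-(5-methoxy-2,2-dimethylchroman-6-yl)ethan-1-iminium chloride | [NH2+]=C(Cc1ccc2OC(C)(C)CCc2c1OC)c1ccc(O)cc1O.[Cl-]
F5 | step 6 | 1-(2,4-dihydroxyphenyl)-2-(5-methoxy-2,2-dimethylchroman-6-yl)ethanone | O=C(Cc1ccc2OC(C)(C)CCc2c1OC)c1ccc(O)cc1O
F6 | step 6 | 7-hydroxy-3-(5-methoxy-2,2-dimethylchroman-6-yl)-4H-chromen-4-one | Oc1ccc2c(=O)c(-c3ccc4OC(C)(C)CCc4c3OC)coc2c1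
F7 | step 9 | 3-(4-bromo-5-methoxy-2,2-dimethylchroman-6-yl)-7-methoxy-4H-chromen-4-one (racemic) | COc1ccc2c(=O)c(-c3ccc4OC(C)(C)CC(Br)c4c3OC)coc2c1
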